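Numbering: ring A = dihydrofuran O1–C2–C3–C3a–C7a. Ring B = the fused 2-pyranone (C3a, C4, O5, C6, C7, C7a) with the styryl group on C6. Ring C = the catechol on C2. Ring D = the 4-hydroxy-2-pyranone bound through C6' to C3.
Enabling feature: the C3–C3a bond ties the enol-type donor carbon C3a of ring B to C3, the α-carbon of the carbonyl-level C6' of ring D and hence also a donor site. This like-polarity bond is reached by letting C3a move from C6' to C3 while C6' is still the carbonyl carbon of a six-membered ring.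
Cuts (retrosynthetic order): O1'–C2' and C5'–C6' of ring D (back to a C3 ester and a dioxinone); C3–C3a (contraction undone, giving a 2,3-dihydropyrano[4,3-b]pyran-4,5-dione); O1–C7a and C2–C3 (aldol/cyclocondensation); the C3a–acetyl bond; the styryl C=C.
Forward: ring B is bought as triacetic acid lactone and extended to the styrylpyranone. A six-membered oxygen ring is annulated onto it and contracted to ring A. Ring D is closed last through an acylketene, and the three silyl ethers are removed at the end.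
Stereochemistry: C2 (S) is set by a catalytic enantioselective Mukaiyama aldol addition and kept because the ring is then closed at O1–C7a, not at C2–O1. C3 (S) is relayed from C2 in the key step (anti iodination, invertive 1,2-shift), and trans is also the more stable arrangement.

Key step: step 8

Abbreviations and numbering: TBS = tert-butyldimethylsilyl, TMS = trimethylsilyl. The six-membered precursor is numbered O1, C2, C3, C4, C4a, C5, O6, C7, C8, C8a; its C4a and C8a become C3a and C7a, and its C4 becomes the ester carbon (later C6').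
Assumption: the D-tryptophan-derived oxazaborolidinone is taken to expose the si face of the aromatic aldehyde, the mirror image of the re-face addition known for the L-series with benzaldehyde. The antipodal catalyst is equally available should the sense prove opposite.

Step 1
Reactants: 1 4-hydroxybenzaldehyde
Product: 2 4-(TBS-oxy)benzaldehyde
Conditions: TBSCl, imidazole, DMF, rt
Reagents that add atoms: tert-butyldimethylsilyl chloride, CC(C)(C)[Si](C)(C)Cl
Why: Imidazole-promoted O-silylation of a phenol gives an aryl silyl ether that tolerates amide bases and brief acid and falls to fluoride at the end.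

Step 2
Reactants: 3 4-hydroxy-6-methyl-2H-pyran-2-one (triacetic acid lactone); 2 4-(TBS-oxy)benzaldehyde
Product: 5 4-hydroxy-6-{2-hydroxy-2-[4-(TBS-oxy)phenyl]ethyl}-2H-pyran-2-one (racemic), via lactone dianion 4 (not isolated)
Conditions: LiN(i-Pr)2 (2.3 equiv), THF, −78 → −20 °C; 2, −78 °C; 1 M HCl
Reagents that add atoms: none
Why: Dianion aldol addition, in which the second deprotonation occurs at the vinylogous C6 methyl group and this last-formed, most reactive site adds to the non-enolisable aldehyde; the carbinol centre is racemic and is erased in step 3.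

Step 3
Reactants: 5 4-hydroxy-6-{2-hydroxy-2-[4-(TBS-oxy)phenyl]ethyl}-2H-pyran-2-one
Product: 6 4-hydroxy-6-[(E)-4-(TBS-oxy)styryl]-2H-pyran-2-one (O-silylated bisnoryangonin)
Conditions: 4-MeC6H4SO3H·H2O (5 mol %), toluene, 90 °C, azeotropic removal of water
Reagents that add atoms: none
Why: Acid-catalysed E1-type dehydration of a donor-substituted benzylic alcohol should give the fully conjugated E-alkene under thermodynamic control.

Step 4
Reactants: 6 4-hydroxy-6-[(E)-4-(TBS-oxy)styryl]-2H-pyran-2-one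
Product: 8 3-acetyl-4-hydroxy-6-[(E)-4-(TBS-oxy)styryl]-2H-pyran-2-one, via enol acetate 7 (not isolated)
Conditions: AcOH, DCC, 4-(dimethylamino)pyridine (0.3 equiv), toluene, rt → 60 °C
Reagents that add atoms: acetic acid, CC(=O)O
Why: Carbodiimide O-acylation followed by the aminopyridine-mediated Fries-type O-to-C acyl shift is the established entry to 3-acyl-4-hydroxy-2-pyranones, the chelated tricarbonyl enol being the thermodynamic sink and C3 the only doubly activated carbon.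

Step 5
Reactants: 8 3-acetyl-4-hydroxy-6-[(E)-4-(TBS-oxy)styryl]-2H-pyran-2-one
Product: 9 4-(TMS-oxy)-3-[1-(TMS-oxy)vinyl]-6-[(E)-4-(TBS-oxy)styryl]-2H-pyran-2-one
Conditions: Me3SiOSO2CF3 (2.4 equiv), Et3N (3 equiv), CH2Cl2, 0 °C; pentane extraction, no aqueous work-up, used crude
Reagents that add atoms: trimethylsilyl trifluoromethanesulfonate, C[Si](C)(C)OS(=O)(=O)C(F)(F)F
Why: Soft enolisation with a silyl triflate and a tertiary amine silylates the acidic 4-OH and turns the methyl ketone into its enol silane, the usual way from a 1,3-dicarbonyl compound to a 1,3-bis(silyloxy)diene.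

Step 6
Reactants: 10 3,4-dihydroxybenzaldehyde
Product: 11 3,4-bis(TBS-oxy)benzaldehyde
Conditions: TBSCl (2.4 equiv), imidazole, DMF, rt
Reagents that add atoms: tert-butyldimethylsilyl chloride, CC(C)(C)[Si](C)(C)Cl
Why: Imidazole-promoted double O-silylation masks the oxidation-prone catechol with the same fluoride-labile group used on the styryl phenol.

Step 7
Reactants: 9 4-(TMS-oxy)-3-[1-(TMS-oxy)vinyl]-6-[(E)-4-(TBS-oxy)styryl]-2H-pyran-2-one; 11 3,4-bis(TBS-oxy)benzaldehyde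
Product: 13 (2S)-2-[3,4-bis(TBS-oxy)phenyl]-7-[(E)-4-(TBS-oxy)styryl]-2,3-dihydro-4H,5H-pyrano[4,3-b]pyran-4,5-dione, via silylated aldol adduct 12 (not isolated)
Conditions: (4R)-2-butyl-4-(1H-indol-3-ylmethyl)-3-(4-tolylsulfonyl)-1,3,2-oxazaborolidin-5-one (20 mol %), EtCN, −78 °C; then CF3CO2H, CH2Cl2, 0 °C
Reagents that add atoms: none
Why: Enantioselective Mukaiyama aldol addition followed by acid-induced cyclocondensation, the stepwise hetero-Diels–Alder manifold known for 1-oxy-3-silyloxydienes and aromatic aldehydes: the boron Lewis acid binds 11, its indole shields one face so that the enol silane adds to the si face and sets C2 as S, and CF3CO2H then lets the carbinol oxygen replace the oxygen substituent at C8a by 6-endo-trig addition–elimination, a closure that leaves the C2–O bond untouched and sidesteps the reversible, unfavourable oxa-Michael addition of a chelated cinnamoylpyranone.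

Step 8
Reactants: 13 (2S)-2-[3,4-bis(TBS-oxy)phenyl]-7-[(E)-4-(TBS-oxy)styryl]-2,3-dihydro-4H,5H-pyrano[4,3-b]pyran-4,5-dione
Product: 16 methyl (2S,3S)-2-[3,4-bis(TBS-oxy)phenyl]-4-oxo-6-[(E)-4-(TBS-oxy)styryl]-2,3-dihydro-4H-furo[3,2-c]pyran-3-carboxylate (trans), via methyl enol ether 14 (not isolated), via iodanyl ketal 15 (not isolated)
Conditions: PhI(OAc)2 (1.1 equiv), HC(OMe)3, H2SO4 (cat.), 0 °C → rt; aq NaHCO3
Reagents that add atoms: trimethyl orthoformate, COC(OC)OC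
Why: Acid and orthoformate turn the C4 ketone into methyl enol ether 14, whose C3 is attacked by the electrophilic trivalent iodine reagent on the face away from the pseudo-equatorial C2 aryl group, and methanol caps the oxocarbenium ion to give the 2,3-trans iodanyl ketal 15. In 15 the equatorial C3–iodine bond lies antiperiplanar to C4–C4a, so C4a (the future C3a) moves from the ketal carbon to C3 as iodobenzene departs, pushed by the two methoxy groups, and the dimethoxycarbenium ion left at C4 ends as the methyl ester, the future C6' of ring D. The closest known reaction type is the oxidative ring contraction of flavanones to trans-2-aryl-2,3-dihydrobenzofuran-3-carboxylates with PhI(OAc)2 or Tl(NO3)3 in trimethyl orthoformate, C4a being here the donor-substituted β-carbon of a vinylogous ester in place of an ortho-alkoxyaryl carbon. Ring A closes by contraction of the six-membered ring: the C4a=C8a π bond bridges to C3 (3-exo-tet) and the C4–C4a bond then breaks, which forms C3–C3a and leaves O1, C2, C3, C3a and C7a as the five-membered ring. The new stereocentre C3 is controlled by C2 through anti iodination followed by inversion in the shift, which places the ester trans to the aryl group (2S,3S), also the more stable arrangement. The enol ether must outrun the styryl alkene and the silyloxyarenes, which is secured because it carries an oxygen donor directly on the double bond while the styryl bond is drained by the pyranone acceptor, and contraction must beat aryl migration and elimination, which ketalisation in the orthoformate medium and the equatorial aryl group favour.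

Step 9
Reactants: 16 methyl (2S,3S)-2-[3,4-bis(TBS-oxy)phenyl]-4-oxo-6-[(E)-4-(TBS-oxy)styryl]-2,3-dihydro-4H-furo[3,2-c]pyran-3-carboxylate
Product: 17 (2S,3S)-2-[3,4-bis(TBS-oxy)phenyl]-4-oxo-6-[(E)-4-(TBS-oxy)styryl]-2,3-dihydro-4H-furo[3,2-c]pyran-3-carboxylic acid
Conditions: Me3SnOH (5 equiv), ClCH2CH2Cl, 70 °C; 5 % aq HCl wash
Reagents that add atoms: trimethyltin hydroxide, C[Sn](C)(C)O
Why: Organotin hydroxide ester cleavage works under nearly neutral conditions and is chosen because hydroxide or alkoxide would enolise C3 and open ring A by β-elimination of the ring B pyranolate; any aryl silyl ether lost here can be restored with TBSCl and imidazole.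

Step 10
Reactants: 17 (2S,3S)-2-[3,4-bis(TBS-oxy)phenyl]-4-oxo-6-[(E)-4-(TBS-oxy)styryl]-2,3-dihydro-4H-furo[3,2-c]pyran-3-carboxylic acid; 18 2,2,6-trimethyl-4H-1,3-dioxin-4-one
Product: 21 (2S,3S)-2-[3,4-bis(TBS-oxy)phenyl]-3-[2-(2,2-dimethyl-4-oxo-4H-1,3-dioxin-6-yl)acetyl]-6-[(E)-4-(TBS-oxy)styryl]-2,3-dihydro-4H-furo[3,2-c]pyran-4-one, via acid chloride 19 (not isolated), via lithium dienolate 20 (not isolated)
Conditions: 17, Me2C=C(Cl)NMe2, CH2Cl2, 0 °C; added to 18 + LiN(i-Pr)2 (2.5 equiv each), THF, −78 °C; AcOH quench at −78 °C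
Reagents that add atoms: none
Why: Claisen-type γ-C-acylation of the dioxinone dienolate by an acid chloride is the known route to 6-(2-oxoalkyl)dioxinones, the chloroenamine makes 19 without acid or base, the second equivalent of 20 takes up the acidic proton of 21, and C3, should it pass through a ketene, is reprotonated to the more stable trans form while C2 is not involved.

Step 11
Reactants: 21 (2S,3S)-2-[3,4-bis(TBS-oxy)phenyl]-3-[2-(2,2-dimethyl-4-oxo-4H-1,3-dioxin-6-yl)acetyl]-6-[(E)-4-(TBS-oxy)styryl]-2,3-dihydro-4H-furo[3,2-c]pyran-4-one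
Product: 23 (2S,3S)-2-[3,4-bis(TBS-oxy)phenyl]-3-(4-hydroxy-2-oxo-2H-pyran-6-yl)-6-[(E)-4-(TBS-oxy)styryl]-2,3-dihydro-4H-furo[3,2-c]pyran-4-one, via acylketene 22 (not isolated)
Conditions: toluene, 110 °C
Reagents that add atoms: none
Why: Retro-hetero-Diels–Alder loss of acetone frees an acylketene that is captured by the enol oxygen of the C6' ketone, the standard neutral closure of 6-substituted 4-hydroxy-2-pyranones, and no reagent is present that could disturb C2 or C3.

Step 12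
Reactants: 23 (2S,3S)-2-[3,4-bis(TBS-oxy)phenyl]-3-(4-hydroxy-2-oxo-2H-pyran-6-yl)-6-[(E)-4-(TBS-oxy)styryl]-2,3-dihydro-4H-furo[3,2-c]pyran-4-one
Product: 24 (2S,3S)-2-(3,4-dihydroxyphenyl)-3-(4-hydroxy-2-oxo-2H-pyran-6-yl)-6-[(E)-4-hydroxystyryl]-2,3-dihydro-4H-furo[3,2-c]pyran-4-one (CNP0330607.1)
Conditions: HF·pyridine, pyridine/THF, 0 °C → rt
Reagents that add atoms: none
Why: Fluoride-driven cleavage of the three aryl silyl ethers in a buffered, weakly acidic medium frees the phenols without the base that could open ring A or either pyranone.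

Compound list
1 | 4-hydroxybenzaldehyde | O=Cc1ccc(O)cc1 | starting material
2 | 4-(TBS-oxy)benzaldehyde | O=Cc1ccc(O[Si](C)(C)C(C)(C)C)cc1 | intermediate
3 | 4-hydroxy-6-methyl-2H-pyran-2-one (triacetic acid lactone) | Cc1cc(O)cc(=O)o1 | starting material
4 | dilithium salt of the O,C-dianion of triacetic acid lactone | [Li+].[Li+].[CH2-]c1cc([O-])cc(=O)o1 | intermediate
5 | 4-hydroxy-6-{2-hydroxy-2-[4-(TBS-oxy)phenyl]ethyl}-2H-pyran-2-one (racemic) | OC(Cc1cc(O)cc(=O)o1)c1ccc(O[Si](C)(C)C(C)(C)C)cc1 | intermediate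
6 | 4-hydroxy-6-[(E)-4-(TBS-oxy)styryl]-2H-pyran-2-one | O=c1cc(O)cc(/C=C/c2ccc(O[Si](C)(C)C(C)(C)C)cc2)o1 | intermediate
7 | 2-oxo-6-[(E)-4-(TBS-oxy)styryl]-2H-pyran-4-yl acetate | CC(=O)Oc1cc(/C=C/c2ccc(O[Si](C)(C)C(C)(C)C)cc2)oc(=O)c1 | intermediate
8 | 3-acetyl-4-hydroxy-6-[(E)-4-(TBS-oxy)styryl]-2H-pyran-2-one | CC(=O)c1c(O)cc(/C=C/c2ccc(O[Si](C)(C)C(C)(C)C)cc2)oc1=O | intermediate
9 | 4-(TMS-oxy)-3-[1-(TMS-oxy)vinyl]-6-[(E)-4-(TBS-oxy)styryl]-2H-pyran-2-one | C=C(O[Si](C)(C)C)c1c(O[Si](C)(C)C)cc(/C=C/c2ccc(O[Si](C)(C)C(C)(C)C)cc2)oc1=O | intermediate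
10 | 3,4-dihydroxybenzaldehyde | O=Cc1ccc(O)c(O)c1 | starting material
11 | 3,4-bis(TBS-oxy)benzaldehyde | O=Cc1ccc(O[Si](C)(C)C(C)(C)C)c(O[Si](C)(C)C(C)(C)C)c1 | intermediate
12 | 3-{(3S)-3-[3,4-bis(TBS-oxy)phenyl]-3-(TMS-oxy)propanoyl}-4-(TMS-oxy)-6-[(E)-4-(TBS-oxy)styryl]-2H-pyran-2-one | O=C(C[C@@H](c1ccc(O[Si](C)(C)C(C)(C)C)c(O[Si](C)(C)C(C)(C)C)c1)O[Si](C)(C)C)c1c(O[Si](C)(C)C)cc(/C=C/c2ccc(O[Si](C)(C)C(C)(C)C)cc2)oc1=O | intermediate
13 | (2S)-2-[3,4-bis(TBS-oxy)phenyl]-7-[(E)-4-(TBS-oxy)styryl]-2,3-dihydro-4H,5H-pyrano[4,3-b]pyran-4,5-dione | O=C1C[C@@H](c3ccc(O[Si](C)(C)C(C)(C)C)c(O[Si](C)(C)C(C)(C)C)c3)Oc2cc(/C=C/c3ccc(O[Si](C)(C)C(C)(C)C)cc3)oc(=O)c12 | intermediate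
14 | (2S)-2-[3,4-bis(TBS-oxy)phenyl]-4-methoxy-7-[(E)-4-(TBS-oxy)styryl]-2H,5H-pyrano[4,3-b]pyran-5-one | COC1=C[C@@H](c3ccc(O[Si](C)(C)C(C)(C)C)c(O[Si](C)(C)C(C)(C)C)c3)Oc2cc(/C=C/c3ccc(O[Si](C)(C)C(C)(C)C)cc3)oc(=O)c12 | intermediate
15 | (2R,3R)-3-[acetoxy(phenyl)-λ3-iodanyl]-2-[3,4-bis(TBS-oxy)phenyl]-4,4-dimethoxy-7-[(E)-4-(TBS-oxy)styryl]-3,4-dihydro-2H,5H-pyrano[4,3-b]pyran-5-one (aryl and iodanyl trans; the C2 descriptor changes only because iodine raises the rank of C3) | COC1(OC)[C@H](I(c4ccccc4)OC(C)=O)[C@@H](c3ccc(O[Si](C)(C)C(C)(C)C)c(O[Si](C)(C)C(C)(C)C)c3)Oc2cc(/C=C/c3ccc(O[Si](C)(C)C(C)(C)C)cc3)oc(=O)c12 | intermediate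
16 | methyl (2S,3S)-2-[3,4-bis(TBS-oxy)phenyl]-4-oxo-6-[(E)-4-(TBS-oxy)styryl]-2,3-dihydro-4H-furo[3,2-c]pyran-3-carboxylate | COC(=O)[C@H]2c3c(cc(/C=C/c4ccc(O[Si](C)(C)C(C)(C)C)cc4)oc3=O)O[C@@H]2c2ccc(O[Si](C)(C)C(C)(C)C)c(O[Si](C)(C)C(C)(C)C)c2 | intermediate
17 | (2S,3S)-2-[3,4-bis(TBS-oxy)phenyl]-4-oxo-6-[(E)-4-(TBS-oxy)styryl]-2,3-dihydro-4H-furo[3,2-c]pyran-3-carboxylic acid | OC(=O)[C@H]2c3c(cc(/C=C/c4ccc(O[Si](C)(C)C(C)(C)C)cc4)oc3=O)O[C@@H]2c2ccc(O[Si](C)(C)C(C)(C)C)c(O[Si](C)(C)C(C)(C)C)c2 | intermediate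
18 | 2,2,6-trimethyl-4H-1,3-dioxin-4-one | CC1=CC(=O)OC(C)(C)O1 | starting material
19 | (2S,3S)-2-[3,4-bis(TBS-oxy)phenyl]-4-oxo-6-[(E)-4-(TBS-oxy)styryl]-2,3-dihydro-4H-furo[3,2-c]pyran-3-carbonyl chloride | O=C(Cl)[C@H]2c3c(cc(/C=C/c4ccc(O[Si](C)(C)C(C)(C)C)cc4)oc3=O)O[C@@H]2c2ccc(O[Si](C)(C)C(C)(C)C)c(O[Si](C)(C)C(C)(C)C)c2 | intermediate
20 | lithium 2,2-dimethyl-6-methylidene-1,3-dioxin-4-olate | [Li+].[O-]C1=CC(=C)OC(C)(C)O1 | intermediate
21 | (2S,3S)-2-[3,4-bis(TBS-oxy)phenyl]-3-[2-(2,2-dimethyl-4-oxo-4H-1,3-dioxin-6-yl)acetyl]-6-[(E)-4-(TBS-oxy)styryl]-2,3-dihydro-4H-furo[3,2-c]pyran-4-one | CC1(C)OC(=O)C=C(CC(=O)[C@H]2c3c(cc(/C=C/c4ccc(O[Si](C)(C)C(C)(C)C)cc4)oc3=O)O[C@@H]2c2ccc(O[Si](C)(C)C(C)(C)C)c(O[Si](C)(C)C(C)(C)C)c2)O1 | intermediate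
22 | acylketene, 5-[(2S,3S)-2-aryl-4-oxo-6-styryl-2,3-dihydrofuro[3,2-c]pyran-3-yl]-3,5-dioxopent-1-en-1-one (tris-TBS ether) | O=C=CC(=O)CC(=O)[C@H]2c3c(cc(/C=C/c4ccc(O[Si](C)(C)C(C)(C)C)cc4)oc3=O)O[C@@H]2c2ccc(O[Si](C)(C)C(C)(C)C)c(O[Si](C)(C)C(C)(C)C)c2 | intermediate
23 | (2S,3S)-2-[3,4-bis(TBS-oxy)phenyl]-3-(4-hydroxy-2-oxo-2H-pyran-6-yl)-6-[(E)-4-(TBS-oxy)styryl]-2,3-dihydro-4H-furo[3,2-c]pyran-4-one | O=c1cc(O)cc([C@H]2c3c(cc(/C=C/c4ccc(O[Si](C)(C)C(C)(C)C)cc4)oc3=O)O[C@@H]2c2ccc(O[Si](C)(C)C(C)(C)C)c(O[Si](C)(C)C(C)(C)C)c2)o1 | intermediate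
24 | (2S,3S)-2-(3,4-dihydroxyphenyl)-3-(4-hydroxy-2-oxo-2H-pyran-6-yl)-6-[(E)-4-hydroxystyryl]-2,3-dihydro-4H-furo[3,2-c]pyran-4-one | O=c1cc(O)cc([C@H]2c3c(cc(/C=C/c4ccc(O)cc4)oc3=O)O[C@@H]2c2ccc(O)c(O)c2)o1 | target

Total step count: 12. Longest linear sequence: 11 steps (steps 1–5 and 7–12, from 4-hydroxybenzaldehyde).

Steps most likely to fail

1. Step 8. Several processes may divert it.
- The iodane may be consumed by the styryl alkene, or by a phenol set free through acid desilylation.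
- The pyranone carbon may migrate more sluggishly than an aryl carbon, so that elimination to the fully unsaturated pyranopyranone or migration of the electron-rich C2 aryl group takes over.
- The acid may open the six-membered ring by retro-oxa-Michael cleavage and erode C2.

The fallback sets out from 6 and 11, comes back at 16, and forms the C2–C3 bond instead of C3–C3a by carbenoid C–H insertion. Aldehyde 11 is reduced with NaBH4 to 3,4-bis(TBS-oxy)benzyl alcohol F1. Pyranone 6 is iodinated at C3 with N-iodosuccinimide to 4-hydroxy-3-iodo-6-[(E)-4-(TBS-oxy)styryl]-2H-pyran-2-one F2. Mitsunobu etherification of F2 with F1 gives the 4-benzyloxy-3-iodopyranone F3. Coupling of F3 with methyl diazoacetate under Pd(PPh3)4 and Et3N gives the pyranonyl diazoacetate F4. Dirhodium tetrakis[N-phthaloyl-(S)-tert-leucinate], Rh2(S-PTTL)4, or its antipode, whichever delivers 2S, then effects the enantioselective 1,5-insertion into the benzylic ether C–H bond, as known for 2-aryl-2,3-dihydrobenzofuran-3-carboxylates. This gives the cis ester F5, and brief treatment with DBU equilibrates C3 to the trans ester 16.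

2. Step 7. The enol silane is deactivated by the lactone carbonyl and offers competing Lewis-basic sites, so turnover or facial selectivity may be poor. During the acid closure the aldol may dehydrate to the cinnamoylpyranone, or the donor-substituted benzylic C–O bond may ionise with loss of configurational purity.

The fallback sets out from 8, comes back at 13, and sets C2 by forming the C2–aryl bond. Ketone 8 is condensed with N,N-dimethylformamide dimethyl acetal to the enaminone F6. Acid cyclises F6 to 7-[(E)-4-(TBS-oxy)styryl]-4H,5H-pyrano[4,3-b]pyran-4,5-dione F7. Commercial 4-bromocatechol is silylated to 4-bromo-1,2-bis(TBS-oxy)benzene F8. Treatment with n-BuLi, then B(Oi-Pr)3 and mild hydrolysis converts F8 into 3,4-bis(TBS-oxy)phenylboronic acid F9. Asymmetric conjugate addition of F9 to F7 then gives 13; it uses Pd(OCOCF3)2 and the suitable antipode of 4-tert-butyl-2-(pyridin-2-yl)-4,5-dihydrooxazole in wet ClCH2CH2Cl, the method known for chromones and flavanones.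

3. Step 10. The dienolate may deprotonate C3 instead of attacking the carbonyl group. This leads to ketene oligomerisation, or to β-elimination of the ring B pyranolate, which opens ring A and destroys C2.

The fallback sets out from 19 and 18, comes back at 21, and avoids any strong base in the presence of the dihydrofuran. Acid chloride 19 is reduced with LiAlH(Ot-Bu)3 at −78 °C to the trans-3-carbaldehyde F10. Dioxinone 18 is converted with LiN(i-Pr)2 and Me3SiCl into 2,2-dimethyl-6-methylidene-4-(TMS-oxy)-1,3-dioxine F11. A vinylogous Mukaiyama aldol addition of F11 to F10 under BF3·OEt2 gives the δ-hydroxy dioxinone F12 as carbinol epimers. Dess–Martin oxidation of F12 gives 21.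

Further compounds
F1 | step 8 | 3,4-bis(TBS-oxy)benzyl alcohol | OCc1ccc(O[Si](C)(C)C(C)(C)C)c(O[Si](C)(C)C(C)(C)C)c1
F2 | step 8 | 4-hydroxy-3-iodo-6-[(E)-4-(TBS-oxy)styryl]-2H-pyran-2-one | O=c1oc(/C=C/c2ccc(O[Si](C)(C)C(C)(C)C)cc2)cc(O)c1I
F3 | step 8 | 4-[3,4-bis(TBS-oxy)benzyloxy]-3-iodo-6-[(E)-4-(TBS-oxy)styryl]-2H-pyran-2-one | O=c1oc(/C=C/c2ccc(O[Si](C)(C)C(C)(C)C)cc2)cc(OCc2ccc(O[Si](C)(C)C(C)(C)C)c(O[Si](C)(C)C(C)(C)C)c2)c1I
F4 | step 8 | methyl 2-diazo-2-{4-[3,4-bis(TBS-oxy)benzyloxy]-2-oxo-6-[(E)-4-(TBS-oxy)styryl]-2H-pyran-3-yl}acetate | COC(=O)C(=[N+]=[N-])c1c(OCc2ccc(O[Si](C)(C)C(C)(C)C)c(O[Si](C)(C)C(C)(C)C)c2)cc(/C=C/c2ccc(O[Si](C)(C)C(C)(C)C)cc2)oc1=O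
F5 | step 8 | methyl (2S,3R)-2-[3,4-bis(TBS-oxy)phenyl]-4-oxo-6-[(E)-4-(TBS-oxy)styryl]-2,3-dihydro-4H-furo[3,2-c]pyran-3-carboxylate (cis) | COC(=O)[C@@H]2c3c(cc(/C=C/c4ccc(O[Si](C)(C)C(C)(C)C)cc4)oc3=O)O[C@@H]2c2ccc(O[Si](C)(C)C(C)(C)C)c(O[Si](C)(C)C(C)(C)C)c2
F6 | step 7 | 3-[(E)-3-(dimethylamino)acryloyl]-4-hydroxy-6-[(E)-4-(TBS-oxy)styryl]-2H-pyran-2-one | CN(C)/C=C/C(=O)c1c(O)cc(/C=C/c2ccc(O[Si](C)(C)C(C)(C)C)cc2)oc1=O
F7 | step 7 | 7-[(E)-4-(TBS-oxy)styryl]-4H,5H-pyrano[4,3-b]pyran-4,5-dione | O=c1ccoc2cc(/C=C/c3ccc(O[Si](C)(C)C(C)(C)C)cc3)oc(=O)c12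
F8 | step 7 | 4-bromo-1,2-bis(TBS-oxy)benzene | Brc1ccc(O[Si](C)(C)C(C)(C)C)c(O[Si](C)(C)C(C)(C)C)c1
F9 | step 7 | 3,4-bis(TBS-oxy)phenylboronic acid | OB(O)c1ccc(O[Si](C)(C)C(C)(C)C)c(O[Si](C)(C)C(C)(C)C)c1
F10 | step 10 | (2S,3S)-2-[3,4-bis(TBS-oxy)phenyl]-4-oxo-6-[(E)-4-(TBS-oxy)styryl]-2,3-dihydro-4H-furo[3,2-c]pyran-3-carbaldehyde | O=C[C@H]2c3c(cc(/C=C/c4ccc(O[Si](C)(C)C(C)(C)C)cc4)oc3=O)O[C@@H]2c2ccc(O[Si](C)(C)C(C)(C)C)c(O[Si](C)(C)C(C)(C)C)c2
F11 | step 10 | 2,2-dimethyl-6-methylidene-4-(TMS-oxy)-1,3-dioxine | C=C1C=C(O[Si](C)(C)C)OC(C)(C)O1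
F12 | step 10 | trans-2-[3,4-bis(TBS-oxy)phenyl]-3-[2-(2,2-dimethyl-4-oxo-4H-1,3-dioxin-6-yl)-1-hydroxyethyl]-6-[(E)-4-(TBS-oxy)styryl]-2,3-dihydro-4H-furo[3,2-c]pyran-4-one (ring configuration as in 16, carbinol epimers) | CC1(C)OC(=O)C=C(CC(O)[C@H]2c3c(cc(/C=C/c4ccc(O[Si](C)(C)C(C)(C)C)cc4)oc3=O)O[C@@H]2c2ccc(O[Si](C)(C)C(C)(C)C)c(O[Si](C)(C)C(C)(C)C)c2)O1
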